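**Retrosynthetic overview**
- Last disconnection: the O1–C2 bond (with the C2 methine) of the 7-hydroxychromenone, which leads back to a 2,4-dihydroxyphenyl benzyl ketone carried on the 8-aryl group of a genistein core. This C–O ring closure is merged with cleavage of all methyl ethers.
- Biaryl C8–C3' bond: 8-iodo-5,7,4'-tri-O-methylgenistein plus an aryl pinacol boronate made in the flask from the bromo deoxybenzoin.
- The genistein pyranone is also made by C–O closure (3,5-dimethoxyphenol + 4-methoxyphenylacetic acid + one carbon from DMF), then iodinated at C8. The bromo deoxybenzoin comes from resorcinol + 3-bromo-4-methoxyphenylacetic acid.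
- Ring order: all benzene rings are bought; genistein pyranone first (step 1), biaryl union (step 4), daidzein pyranone last (step 5).

Assumption: the target has no stereocentre and its biaryl axis is drawn without configuration, so it is treated as configurationally labile and nothing has to be set.

**Step 1**
Reactants: 1 3,5-dimethoxyphenol; 2 4-methoxyphenylacetic acid
Product: 4 5,7-dimethoxy-3-(4-methoxyphenyl)-4H-chromen-4-one, via deoxybenzoin 3 (not isolated)
Conditions: BF3·OEt2 (neat, as solvent), 85 °C; then DMF, MsCl, 50 → 80 °C; aq. NaOAc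
Reagents that add atoms: N,N-dimethylformamide (DMF), CN(C)C=O
Why: Friedel–Crafts acylation ortho to the free OH (chelation-controlled) gives the deoxybenzoin as its BF2 chelate, then the DMF/MsCl Vilsmeier reagent inserts the C2 methine and the only free phenolic oxygen closes the pyranone by addition–elimination (deoxybenzoin isoflavone synthesis).

**Step 2**
Reactants: 4 5,7-dimethoxy-3-(4-methoxyphenyl)-4H-chromen-4-one
Product: 5 8-iodo-5,7-dimethoxy-3-(4-methoxyphenyl)-4H-chromen-4-one
Conditions: NIS (1.1 equiv), TFA (0.2 equiv), MeCN, 0 °C → rt, dark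
Reagents that add atoms: N-iodosuccinimide (NIS), O=C1CCC(=O)N1I
Why: Electrophilic aromatic iodination; with the 5-oxygen methylated, attack goes to C8 (activated by O1, 7-OMe and 5-OMe, less hindered than C6 between two methoxy groups) and not to the less electron-rich anisyl ring.

**Step 3**
Reactants: 6 resorcinol; 7 3-bromo-4-methoxyphenylacetic acid
Product: 8 2-(3-bromo-4-methoxyphenyl)-1-(2,4-dihydroxyphenyl)ethan-1-one
Conditions: BF3·OEt2 (neat, as solvent), 85 °C; aq. NaOAc
Reagents that add atoms: none
Why: Friedel–Crafts acylation of resorcinol at C4 (para to one OH, ortho to the other) by the BF3-activated acid; the bromoanisole ring is far less nucleophilic, so the acid does not acylate itself.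

**Step 4**
Reactants: 8 2-(3-bromo-4-methoxyphenyl)-1-(2,4-dihydroxyphenyl)ethan-1-one; 5 8-iodo-5,7-dimethoxy-3-(4-methoxyphenyl)-4H-chromen-4-one
Product: 10 8-{5-[2-(2,4-dihydroxyphenyl)-2-oxoethyl]-2-methoxyphenyl}-5,7-dimethoxy-3-(4-methoxyphenyl)-4H-chromen-4-one, via pinacol boronate 9 (not isolated)
Conditions: B2pin2, KOAc, Pd(dppf)Cl2 (3 mol %), 1,4-dioxane, 90 °C; then 5, Pd(OAc)2/SPhos (5/10 mol %), aq. K3PO4, 90 °C
Reagents that add atoms: none
Why: Miyaura borylation of the aryl bromide followed in the same flask by Suzuki–Miyaura coupling with the di-ortho-oxygenated aryl iodide; SPhos-ligated zerovalent palladium is a proven system for tri-ortho-substituted biaryls, and phenols, ketone and chromone tolerate acetate and aqueous phosphate.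

**Step 5**
Reactants: 10 8-{5-[2-(2,4-dihydroxyphenyl)-2-oxoethyl]-2-methoxyphenyl}-5,7-dimethoxy-3-(4-methoxyphenyl)-4H-chromen-4-one
Product: 12 5,7-dihydroxy-8-[2-hydroxy-5-(7-hydroxy-4-oxo-4H-chromen-3-yl)phenyl]-3-(4-hydroxyphenyl)-4H-chromen-4-one, via hexahydroxy deoxybenzoin 11 (not isolated)
Conditions: BBr3 (10 equiv), CH2Cl2, −78 → 40 °C; then DMF, MsCl, 0 → 60 °C; MeOH, then aq. HCl
Reagents that add atoms: N,N-dimethylformamide (DMF), CN(C)C=O
Why: Proposed new method: a boron tribromide-templated Vilsmeier annulation run on the aryl dibromoborates left by ether cleavage. BBr3 first cleaves the four aryl methyl ethers (O–B coordination, SN2 attack of bromide on methyl) and leaves every phenol as an ArO–BBr2 ester, with the o-acylphenol of the deoxybenzoin locked as a six-membered O,O-boron chelate. That chelate is the BBr2 counterpart of the BF2 chelate that makes the benzylic CH2 enolise in the known annulation, while all other phenols stay masked on boron and cannot be O-formylated or mesylated. The chloromethyleneiminium ion from DMF/MsCl then C-formylates the boron enolate, and the chelated phenolic oxygen adds to the iminium carbon and expels Me2NH to form the O1–C2 bond (completed on methanolysis of the B–O bonds); there is only one ortho oxygen on the resorcinol ring, so no regiochemical choice arises. Closest known reaction type: the BF3·OEt2/DMF/MsCl deoxybenzoin-to-isoflavone annulation and, separately, BBr3 demethylation.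

**Compound list**
1 | 3,5-dimethoxyphenol | COc1cc(O)cc(OC)c1 | starting material
2 | 4-methoxyphenylacetic acid | COc1ccc(CC(=O)O)cc1 | starting material
3 | 1-(2-hydroxy-4,6-dimethoxyphenyl)-2-(4-methoxyphenyl)ethan-1-one | COc1ccc(CC(=O)c2c(O)cc(OC)cc2OC)cc1 | intermediate
4 | 5,7-dimethoxy-3-(4-methoxyphenyl)-4H-chromen-4-one | COc1ccc(-c2coc3cc(OC)cc(OC)c3c2=O)cc1 | intermediate
5 | 8-iodo-5,7-dimethoxy-3-(4-methoxyphenyl)-4H-chromen-4-one | COc1ccc(-c2coc3c(I)c(OC)cc(OC)c3c2=O)cc1 | intermediate
6 | resorcinol (benzene-1,3-diol) | Oc1cccc(O)c1 | starting material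
7 | 3-bromo-4-methoxyphenylacetic acid | COc1ccc(CC(=O)O)cc1Br | starting material
8 | 2-(3-bromo-4-methoxyphenyl)-1-(2,4-dihydroxyphenyl)ethan-1-one | COc1ccc(CC(=O)c2ccc(O)cc2O)cc1Br | intermediate
9 | 1-(2,4-dihydroxyphenyl)-2-[4-methoxy-3-(4,4,5,5-tetramethyl-1,3,2-dioxaborolan-2-yl)phenyl]ethan-1-one | COc1ccc(CC(=O)c2ccc(O)cc2O)cc1B1OC(C)(C)C(C)(C)O1 | intermediate
10 | 8-{5-[2-(2,4-dihydroxyphenyl)-2-oxoethyl]-2-methoxyphenyl}-5,7-dimethoxy-3-(4-methoxyphenyl)-4H-chromen-4-one | COc1ccc(-c2coc3c(-c4cc(CC(=O)c5ccc(O)cc5O)ccc4OC)c(OC)cc(OC)c3c2=O)cc1 | intermediate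
11 | 8-{5-[2-(2,4-dihydroxyphenyl)-2-oxoethyl]-2-hydroxyphenyl}-5,7-dihydroxy-3-(4-hydroxyphenyl)-4H-chromen-4-one (present as its aryl borate esters) | Oc1ccc(-c2coc3c(-c4cc(CC(=O)c5ccc(O)cc5O)ccc4O)c(O)cc(O)c3c2=O)cc1 | intermediate
12 | 5,7-dihydroxy-8-[2-hydroxy-5-(7-hydroxy-4-oxo-4H-chromen-3-yl)phenyl]-3-(4-hydroxyphenyl)-4H-chromen-4-one | O=c1c(-c2ccc(O)c(-c3c(O)cc(O)c4c(=O)c(-c5ccc(O)cc5)coc34)c2)coc2cc(O)ccc12 | target

**Totals**
Total steps: 5. Longest linear sequence: 4 steps (steps 1, 2, 4, 5, from 1 and 2 to 12).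

**Steps most likely to fail**

Step 5 (the proposed new method). The boron-complexed polyphenol may precipitate or the Vilsmeier reagent may be consumed by the excess boron bromide, leaving uncyclised 11. The fallback uses known chemistry and separates ring closure from deprotection. It sets out from 10: the classical BF3·OEt2/DMF/MsCl annulation closes the second pyranone on the methyl-protected substrate and gives 8-[5-(7-hydroxy-4-oxo-4H-chromen-3-yl)-2-methoxyphenyl]-5,7-dimethoxy-3-(4-methoxyphenyl)-4H-chromen-4-one F6, which is isolated and purified. A separate BBr3 demethylation in CH2Cl2 then cleaves the four methyl ethers and comes back to the route at 12.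

Step 4 (hindered coupling with an unprotected partner). The free phenols and enolisable ketone of 9 may slow the catalyst, and the ortho-methoxy boronate may protodeboronate before it meets the di-ortho-substituted iodide. The fallback closes the daidzein ring before the biaryl union and couples two fully protected isoflavones. It sets out from 8: BF3·OEt2/DMF/MsCl gives 3-(3-bromo-4-methoxyphenyl)-7-hydroxy-4H-chromen-4-one F2, and MeI/K2CO3 gives 3-(3-bromo-4-methoxyphenyl)-7-methoxy-4H-chromen-4-one F3. Miyaura borylation (B2pin2, Pd(dppf)Cl2, KOAc) gives the isolable 7-methoxy-3-[4-methoxy-3-(4,4,5,5-tetramethyl-1,3,2-dioxaborolan-2-yl)phenyl]-4H-chromen-4-one F4. Suzuki–Miyaura coupling of F4 with 5 (Pd(PPh3)4, aq. Na2CO3, DME, 85 °C) gives 5,7-dimethoxy-8-[2-methoxy-5-(7-methoxy-4-oxo-4H-chromen-3-yl)phenyl]-3-(4-methoxyphenyl)-4H-chromen-4-one F5, and BBr3 in CH2Cl2 removes the five methyl groups and comes back to the route at 12.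

Step 2 (site of iodination). NIS may give some 6-iodo or 6,8-diiodo product, or attack the anisyl ring. The fallback introduces iodine before the pyranone exists, where the free OH dictates the site. It sets out from 3, which is isolated by stopping step 1 after the acylation. NIS in MeCN at 0 °C iodinates ortho to the chelated free OH and gives 1-(2-hydroxy-3-iodo-4,6-dimethoxyphenyl)-2-(4-methoxyphenyl)ethan-1-one F1. DMF dimethyl acetal (toluene, 100 °C, then dilute HCl) closes the ring through that same oxygen, which places iodine at C8 and comes back to the route at 5.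

**Further compounds**
F1 | step 2 | 1-(2-hydroxy-3-iodo-4,6-dimethoxyphenyl)-2-(4-methoxyphenyl)ethan-1-one | COc1ccc(CC(=O)c2c(O)c(I)c(OC)cc2OC)cc1
F2 | step 4 | 3-(3-bromo-4-methoxyphenyl)-7-hydroxy-4H-chromen-4-one | COc1ccc(-c2coc3cc(O)ccc3c2=O)cc1Br
F3 | step 4 | 3-(3-bromo-4-methoxyphenyl)-7-methoxy-4H-chromen-4-one | COc1ccc(-c2coc3cc(OC)ccc3c2=O)cc1Br
F4 | step 4 | 7-methoxy-3-[4-methoxy-3-(4,4,5,5-tetramethyl-1,3,2-dioxaborolan-2-yl)phenyl]-4H-chromen-4-one | COc1ccc(-c2coc3cc(OC)ccc3c2=O)cc1B1OC(C)(C)C(C)(C)O1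
F5 | step 4 | 5,7-dimethoxy-8-[2-methoxy-5-(7-methoxy-4-oxo-4H-chromen-3-yl)phenyl]-3-(4-methoxyphenyl)-4H-chromen-4-one | COc1ccc(-c2coc3c(-c4cc(-c5coc6cc(OC)ccc6c5=O)ccc4OC)c(OC)cc(OC)c3c2=O)cc1
F6 | step 5 | 8-[5-(7-hydroxy-4-oxo-4H-chromen-3-yl)-2-methoxyphenyl]-5,7-dimethoxy-3-(4-methoxyphenyl)-4H-chromen-4-one | COc1ccc(-c2coc3c(-c4cc(-c5coc6cc(O)ccc6c5=O)ccc4OC)c(OC)cc(OC)c3c2=O)cc1
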